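## Retrosynthetic overview

1. The target comes from silyl ether 25. Ring alkene 17 (C6=C7) is joined to (2Z,4E)-iodo diene 22 by syn-hydroboration anti to the angular methyl, B/Zn exchange and Negishi alkenylation. This sets C6 and C7 and carries the Z,E-diene in unchanged.
2. Compound 17 comes from bicyclic dienol 15 by OH-directed epoxidation (C2, C3) and acetylation.
3. Key step: 15 comes from the eight-membered allylic ether 12 by a transannular [2,3]-Wittig ring contraction. It forms C1–C10, closes the cycloheptene, and sets C10 and C1 by chirality transfer from C7–O.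
4. Compound 12 comes from RCM of the allyl ether of cyclopentenol 10. Compound 10 comes from (R)-limonene oxide by cleavage and aldol, Criegee rearrangement (isopropenyl to OAc with retention), methylenation and B-alkyl Suzuki coupling.
5. Ring order: cyclopentene, then the temporary eight-membered ether, then the cycloheptene.

Assumption and labels: the Ca=Cb bond is taken as Z exactly as written in the SMILES. C1 = CHOAc, C2/C3 = epoxide CH/C(Me), C4 and C5 = CH2, C6 = ring-fusion CH, C7 = CH bearing the side chain, C8 and C9 = CH2, C10 = C(Me). The side chain is Ca(Me)=Cb–Cc=Cd–Ce(Me)2OH.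

## Route

Step 1
Reactants: 1 (R)-(+)-limonene 1,2-oxide (commercial cis/trans mixture)
Product: 2 (3R)-6-oxo-3-(prop-1-en-2-yl)heptanal
Conditions: H5IO6, THF/H2O, 0 °C to rt
Reagents that add atoms: water O
Why: Acidic epoxide hydrolysis followed by Malaprade glycol cleavage opens only the former ring alkene, and the limonene stereocentre is untouched.

Step 2
Reactants: 2 (3R)-6-oxo-3-(prop-1-en-2-yl)heptanal
Product: 3 (5S)-2-methyl-5-(prop-1-en-2-yl)cyclopent-1-ene-1-carbaldehyde
Conditions: piperidine (cat.), AcOH (cat.), toluene, reflux (Dean–Stark)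
Reagents that add atoms: none
Why: An amine-catalysed intramolecular aldol condensation (aldehyde α-carbon onto the methyl ketone) gives the known cyclopentene carbaldehyde without touching the stereocentre.

Step 3
Reactants: 3 (5S)-2-methyl-5-(prop-1-en-2-yl)cyclopent-1-ene-1-carbaldehyde
Product: 6 (1R)-2-formyl-3-methylcyclopent-2-en-1-yl acetate, via methoxy hydroperoxide 4 (not isolated), via peracetate 5 (not isolated)
Conditions: O3, CH2Cl2/MeOH, −78 °C (Sudan III end point); then Ac2O, Et3N, DMAP (cat.), CH2Cl2, 0 °C to reflux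
Reagents that add atoms: ozone [O-][O+]=O; methanol CO
Why: Ozone attacks only the electron-rich isopropenyl group because the ring alkene is a deactivated enal, and the Criegee rearrangement of the acylated α-methoxy hydroperoxide moves C7 from carbon to oxygen with retention, giving the (R)-allylic C7–O centre.

Step 4
Reactants: 6 (1R)-2-formyl-3-methylcyclopent-2-en-1-yl acetate
Product: 8 (1R)-2-ethenyl-3-methylcyclopent-2-en-1-ol, via dienyl acetate 7 (not isolated)
Conditions: Ph3PCH3Br, KHMDS, THF, −78 to 0 °C; then K2CO3 (cat.), MeOH, rt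
Reagents that add atoms: methyltriphenylphosphonium bromide C[P+](c1ccccc1)(c1ccccc1)c1ccccc1.[Br-]
Why: Wittig methylenation of the aldehyde is fast at low temperature, and telescoped methanolysis removes the allylic acetate before any Pd(0) chemistry.

Step 5
Reactants: 8 (1R)-2-ethenyl-3-methylcyclopent-2-en-1-ol
Product: 10 (1R)-3-methyl-2-(3-methylbut-3-en-1-yl)cyclopent-2-en-1-ol, via bis(9-BBN) adduct 9 (not isolated)
Conditions: 9-BBN (2.2 equiv), THF, 0 °C to rt; then 2-bromopropene, PdCl2(dppf) (5 mol %), 3 M aq NaOH, 50 °C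
Reagents that add atoms: 2-bromopropene CC(Br)=C
Why: 9-BBN adds only to the monosubstituted end of the diene, and the B-alkyl Suzuki–Miyaura coupling installs C4–C3(Me)=CH2 while the tetrasubstituted alkene stays inert.

Step 6
Reactants: 10 (1R)-3-methyl-2-(3-methylbut-3-en-1-yl)cyclopent-2-en-1-ol
Product: 11 (3R)-1-methyl-2-(3-methylbut-3-en-1-yl)-3-(prop-2-en-1-yloxy)cyclopent-1-ene
Conditions: NaH, allyl bromide, TBAI (cat.), THF/DMF, 0 °C to rt
Reagents that add atoms: allyl bromide C=CCBr
Why: Williamson etherification attaches C1 and C2 to the C7 oxygen without touching the C–O stereocentre.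

Step 7
Reactants: 11 (3R)-1-methyl-2-(3-methylbut-3-en-1-yl)-3-(prop-2-en-1-yloxy)cyclopent-1-ene
Product: 12 (3Z,9aR)-4,7-dimethyl-2,5,6,8,9,9a-hexahydrocyclopenta[b]oxocine
Conditions: Grubbs II (10 mol %), 1,4-benzoquinone (cat.), toluene (1 mM), 80 °C
Reagents that add atoms: none
Why: Ring-closing metathesis of the only two reactive alkenes, held on adjacent ring atoms, gives the fused eight-membered ether, whose new C2=C3 bond must be Z.

Step 8
Reactants: 12 (3Z,9aR)-4,7-dimethyl-2,5,6,8,9,9a-hexahydrocyclopenta[b]oxocine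
Product: 15 (3aS,4R)-3a,6-dimethyl-2,3,3a,4,7,8-hexahydroazulen-4-ol, via 2-lithio oxocene 13 (not isolated), via lithium alkoxide 14 (not isolated)
Conditions: n-BuLi (1.5 equiv), THF, −78 to −20 °C; then H2O
Reagents that add atoms: none
Why: In this transannular [2,3]-Wittig ring contraction the α-oxyallyl anion at C1 attacks C10 suprafacially on the face of the C7–O bond (setting quaternary C10), and the C3–C4–C5 tether forces C2 to the side of C5, so the C1 oxygen ends anti to the angular methyl and the alkene moves to C6=C7.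

Step 9
Reactants: 15 (3aS,4R)-3a,6-dimethyl-2,3,3a,4,7,8-hexahydroazulen-4-ol
Product: 16 (3aS,4S,5S,6R)-5,6-epoxy-3a,6-dimethyl-2,3,3a,4,5,6,7,8-octahydroazulen-4-ol (epoxide syn to OH)
Conditions: VO(acac)2 (2 mol %), t-BuOOH (1.1 equiv), CH2Cl2, 0 °C
Reagents that add atoms: tert-butyl hydroperoxide CC(C)(C)OO
Why: Vanadium-catalysed hydroxyl-directed epoxidation delivers oxygen to the allylic C2=C3 bond on the face of the C1–OH (cycloheptenols give cis products), much faster than to the homoallylic C6=C7 bond.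

Step 10
Reactants: 16 (3aS,4S,5S,6R)-5,6-epoxy-3a,6-dimethyl-2,3,3a,4,5,6,7,8-octahydroazulen-4-ol
Product: 17 (3aS,4S,5S,6R)-5,6-epoxy-3a,6-dimethyl-2,3,3a,4,5,6,7,8-octahydroazulen-4-yl acetate
Conditions: Ac2O, pyridine, DMAP (cat.), CH2Cl2, rt
Reagents that add atoms: acetic anhydride CC(=O)OC(C)=O
Why: DMAP-catalysed acylation of the only hydroxyl group proceeds with no change at any stereocentre.

Step 11
Reactants: 18 2-methylbut-3-en-2-ol; 19 (E)-crotonaldehyde
Product: 20 (E)-4-hydroxy-4-methylpent-2-enal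
Conditions: Hoveyda–Grubbs II (2 mol %), CH2Cl2, 40 °C
Reagents that add atoms: none
Why: Olefin cross metathesis between a hindered tertiary allylic alcohol and an enal is selective for the E cross product.

Step 12
Reactants: 20 (E)-4-hydroxy-4-methylpent-2-enal
Product: 21 (E)-4-methyl-4-(triethylsilyloxy)pent-2-enal
Conditions: TESOTf, 2,6-lutidine, CH2Cl2, −78 to 0 °C
Reagents that add atoms: triethylsilyl triflate CC[Si](CC)(CC)OS(=O)(=O)C(F)(F)F
Why: Silyl triflate silylation masks the acidic tertiary OH so that it cannot protonate the organozinc reagent in step 14.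

Step 13
Reactants: 21 (E)-4-methyl-4-(triethylsilyloxy)pent-2-enal
Product: 22 (2Z,4E)-2-iodo-6-methyl-6-(triethylsilyloxy)hepta-2,4-diene
Conditions: EtPPh3I, n-BuLi, THF, rt; I2, −78 °C; NaHMDS, −20 °C; then 21, −78 °C
Reagents that add atoms: ethyltriphenylphosphonium iodide CC[P+](c1ccccc1)(c1ccccc1)c1ccccc1.[I-]; iodine II
Why: The Stork–Zhao-type Wittig reaction of the α-iodoethylidene ylide gives the (Z)-2-iodoalk-2-ene (iodine cis to the chain), and the E-enal geometry is kept.

Step 14
Reactants: 17 (3aS,4S,5S,6R)-5,6-epoxy-3a,6-dimethyl-2,3,3a,4,5,6,7,8-octahydroazulen-4-yl acetate; 22 (2Z,4E)-2-iodo-6-methyl-6-(triethylsilyloxy)hepta-2,4-diene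
Product: 25 triethylsilyl ether of the target, via diethylborane adduct 23 (not isolated), via isopropylzinc species 24 (not isolated)
Conditions: Et2BH (from BH3·SMe2 + Et3B), 50 °C; i-Pr2Zn, rt, then volatiles off in vacuo; 22, Pd(dba)2 (5 mol %), P(o-tol)3 (10 mol %), THF, rt to 40 °C
Reagents that add atoms: none
Why: Syn-hydroboration of the only alkene from the face opposite the angular methyl puts H on C6 (trans ring fusion) and boron on C7 cis to it, and the boron–zinc exchange and Negishi coupling both go with retention at C7 and at the Z-iodide.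

Step 15
Reactants: 25 triethylsilyl ether of the target
Product: 26 target, (1R,3aS,4S,5S,6R,8aS)-5,6-epoxy-1-[(2Z,4E)-6-hydroxy-6-methylhepta-2,4-dien-2-yl]-3a,6-dimethyldecahydroazulen-4-yl acetate
Conditions: TBAF, AcOH (1:1), THF, 0 °C to rt
Reagents that add atoms: none
Why: Buffered fluoride desilylation frees the tertiary allylic alcohol without touching the acetate, the epoxide or the diene geometry.

## Compound list

1 | (R)-(+)-limonene 1,2-oxide (cis/trans mixture) | CC(=C)[C@@H]1CCC2(C)OC2C1 | starting material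
2 | (3R)-6-oxo-3-(prop-1-en-2-yl)heptanal | CC(=O)CC[C@H](CC=O)C(C)=C | intermediate
3 | (5S)-2-methyl-5-(prop-1-en-2-yl)cyclopent-1-ene-1-carbaldehyde | CC1=C(C=O)[C@@H](CC1)C(C)=C | intermediate
4 | 5-(1-hydroperoxy-1-methoxyethyl)-2-methylcyclopent-1-ene-1-carbaldehyde (ring centre as in 3, peroxyketal carbon as both epimers) | CC1=C(C=O)[C@@H](CC1)C(C)(OC)OO | intermediate
5 | peracetate of 4 | CC1=C(C=O)[C@@H](CC1)C(C)(OC)OOC(C)=O | intermediate
6 | (1R)-2-formyl-3-methylcyclopent-2-en-1-yl acetate | CC1=C(C=O)[C@@H](CC1)OC(C)=O | intermediate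
7 | (1R)-2-ethenyl-3-methylcyclopent-2-en-1-yl acetate | CC1=C(C=C)[C@@H](CC1)OC(C)=O | intermediate
8 | (1R)-2-ethenyl-3-methylcyclopent-2-en-1-ol | CC1=C(C=C)[C@@H](CC1)O | intermediate
9 | O-(9-BBN) borinate of 8 carrying a 2-(9-BBN)ethyl group in place of the vinyl group | CC1=C(CCB2C3CCCC2CCC3)[C@@H](CC1)OB1C2CCCC1CCC2 | intermediate
10 | (1R)-3-methyl-2-(3-methylbut-3-en-1-yl)cyclopent-2-en-1-ol | CC1=C(CCC(C)=C)[C@@H](CC1)O | intermediate
11 | (3R)-1-methyl-2-(3-methylbut-3-en-1-yl)-3-(prop-2-en-1-yloxy)cyclopent-1-ene | CC1=C(CCC(C)=C)[C@@H](CC1)OCC=C | intermediate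
12 | (3Z,9aR)-4,7-dimethyl-2,5,6,8,9,9a-hexahydrocyclopenta[b]oxocine | CC1=C2CC/C(C)=C\CO[C@@H]2CC1 | intermediate
13 | 2-lithio derivative of 12 (anion at C1) | CC1=C2CC/C(C)=C\C([Li])O[C@@H]2CC1 | intermediate
14 | lithium alkoxide of 15 | [Li]O[C@@H]1C=C(C)CCC2=CCC[C@]12C | intermediate
15 | (3aS,4R)-3a,6-dimethyl-2,3,3a,4,7,8-hexahydroazulen-4-ol (OH anti to the angular methyl) | O[C@@H]1C=C(C)CCC2=CCC[C@]12C | intermediate
16 | (3aS,4S,5S,6R)-5,6-epoxy-3a,6-dimethyl-2,3,3a,4,5,6,7,8-octahydroazulen-4-ol (epoxide syn to OH) | O[C@@H]1[C@@H]2O[C@]2(C)CCC2=CCC[C@]12C | intermediate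
17 | acetate of 16 | CC(=O)O[C@@H]1[C@@H]2O[C@]2(C)CCC2=CCC[C@]12C | intermediate
18 | 2-methylbut-3-en-2-ol | CC(C)(O)C=C | starting material
19 | (E)-crotonaldehyde | C/C=C/C=O | starting material
20 | (E)-4-hydroxy-4-methylpent-2-enal | CC(C)(O)/C=C/C=O | intermediate
21 | (E)-4-methyl-4-(triethylsilyloxy)pent-2-enal | CC[Si](CC)(CC)OC(C)(C)/C=C/C=O | intermediate
22 | (2Z,4E)-2-iodo-6-methyl-6-(triethylsilyloxy)hepta-2,4-diene | I/C(C)=C\C=C\C(C)(C)O[Si](CC)(CC)CC | intermediate
23 | C7-diethylboryl trans-fused epoxy acetate (B cis to H6, anti to the angular methyl) | CC(=O)O[C@@H]1[C@@H]2O[C@]2(C)CC[C@H]2[C@H](B(CC)CC)CC[C@]12C | intermediate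
24 | C7-(isopropylzincio) analogue of 23, same configuration | CC(=O)O[C@@H]1[C@@H]2O[C@]2(C)CC[C@H]2[C@H]([Zn]C(C)C)CC[C@]12C | intermediate
25 | triethylsilyl ether of the target | CC(=O)O[C@@H]1[C@@H]2O[C@]2(C)CC[C@H]2[C@H](/C(C)=C\C=C\C(C)(C)O[Si](CC)(CC)CC)CC[C@]12C | intermediate
26 | target; (1S,2S,3R,6S,7R,10S) in the route labels, Ca=Cb Z, Cc=Cd E | CC(=O)O[C@@H]1[C@@H]2O[C@]2(C)CC[C@H]2[C@H](/C(C)=C\C=C\C(C)(C)O)CC[C@]12C | target

## Step count

Total step count: 15.
Longest linear sequence: 12 (steps 1–10, 14, 15).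

## Steps most likely to fail

**Step 7.** This RCM must form an eight-membered ring and a trisubstituted alkene, so dimerisation or allyl-ether isomerisation may win. The fallback closes the same ring at C3–C4 by an intramolecular B-alkyl Suzuki coupling instead of at C2=C3. It sets out from 8. Commercial (Z)-3-iodobut-2-en-1-ol is brominated (CBr4, PPh3) to (Z)-1-bromo-3-iodobut-2-ene F1. Compound 8 is O-alkylated with it (NaH, THF/DMF) to the (Z)-3-iodobut-2-enyl ether F2. 9-BBN then adds only to the vinyl group to give the B-alkyl-9-BBN borane F3. Slow addition of this borane to PdCl2(dppf), AsPh3 and Cs2CO3 in DMF/THF/H2O closes the ring with retention at the Z-iodide. The fallback comes back to the route at 12, so 10 and 11 are skipped.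

**Step 8.** A [1,2]-shift, 1,4-elimination or deprotonation at C7 may compete with the transannular [2,3] shift. The fallback makes the same C1–C10 bond on the open chain by a chelate-controlled glycolate Ireland–Claisen [3,3] rearrangement and closes the seven-membered ring afterwards. It sets out from 10.
- DCC/DMAP esterification with (4-methoxybenzyloxy)acetic acid gives the glycolate ester F4.
- LDA then TMSCl (THF, −78 °C) gives the chelation-derived (Z)-silyl ketene acetal F5.
- On warming, this rearranges on the face of the C7–O bond through the chair arrangement, which gives the required C1 configuration, to the trimethylsilyl ester F6.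
- Work-up hydrolyses it to the α-PMB-oxy acid F7.
- TMSCHN2 gives the methyl ester F8, and DIBAL-H (−78 °C) gives the aldehyde F9.
- Ph3P=CH2 gives the PMB-protected trienol F10, and DDQ gives the free trienol F11.
- Grubbs II closes C2=C3, and the fallback comes back to the route at 15.

**Step 14.** The alkene is hindered, the facial preference rests on the angular methyl, and the sec-alkyl/α-methylalkenyl Negishi coupling may lose out to β-hydride elimination. The fallback switches from a configurationally defined organozinc to a diastereoconvergent radical coupling. It sets out from 17. BH3·THF gives the monoalkylborane F12, and NaBO3·4H2O oxidises it to the C7 alcohol F13. I2, PPh3 and imidazole give the inverted C7 iodide F14. Nickel-catalysed reductive cross-electrophile coupling with 22 (NiBr2·glyme, dtbbpy, Mn, DMA) runs through the C7 radical, which bonds trans to the C5 substituent on C6, with the alkenyl geometry kept. The fallback comes back to the route at 25.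

Further compounds
F1 | step 7 | (Z)-1-bromo-3-iodobut-2-ene | BrC/C=C(/C)I
F2 | step 7 | (1R)-2-ethenyl-3-methylcyclopent-2-en-1-yl (Z)-3-iodobut-2-en-1-yl ether | CC1=C(C=C)[C@@H](CC1)OC/C=C(/C)I
F3 | step 7 | B-alkyl-9-BBN borane from F2 | CC1=C(CCB2C3CCCC2CCC3)[C@@H](CC1)OC/C=C(/C)I
F4 | step 8 | (1R)-3-methyl-2-(3-methylbut-3-en-1-yl)cyclopent-2-en-1-yl (4-methoxybenzyloxy)acetate | CC1=C(CCC(C)=C)[C@@H](CC1)OC(=O)COCc1ccc(OC)cc1
F5 | step 8 | (Z)-trimethylsilyl ketene acetal of F4 (OPMB cis to OSi) | CC1=C(CCC(C)=C)[C@@H](CC1)O/C(O[Si](C)(C)C)=C/OCc1ccc(OC)cc1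
F6 | step 8 | trimethylsilyl ester of F7 | C=C(C)CCC1=CCC[C@]1(C)[C@H](OCc1ccc(OC)cc1)C(=O)O[Si](C)(C)C
F7 | step 8 | 2-(4-methoxybenzyloxy)-2-[1-methyl-2-(3-methylbut-3-en-1-yl)cyclopent-2-en-1-yl]acetic acid (C1 and C10 as in 15) | C=C(C)CCC1=CCC[C@]1(C)[C@H](OCc1ccc(OC)cc1)C(=O)O
F8 | step 8 | methyl ester of F7 | C=C(C)CCC1=CCC[C@]1(C)[C@H](OCc1ccc(OC)cc1)C(=O)OC
F9 | step 8 | aldehyde from F8 | C=C(C)CCC1=CCC[C@]1(C)[C@H](OCc1ccc(OC)cc1)C=O
F10 | step 8 | PMB ether of F11 | C=C(C)CCC1=CCC[C@]1(C)[C@H](OCc1ccc(OC)cc1)C=C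
F11 | step 8 | 1-[1-methyl-2-(3-methylbut-3-en-1-yl)cyclopent-2-en-1-yl]prop-2-en-1-ol (C1 and C10 as in 15) | C=C(C)CCC1=CCC[C@]1(C)[C@H](O)C=C
F12 | step 14 | C7 monoalkylborane of 17 (B cis to H6) | CC(=O)O[C@@H]1[C@@H]2O[C@]2(C)CC[C@H]2[C@H](B)CC[C@]12C
F13 | step 14 | C7 alcohol (OH cis to H6) | CC(=O)O[C@@H]1[C@@H]2O[C@]2(C)CC[C@H]2[C@H](O)CC[C@]12C
F14 | step 14 | C7 iodide (inverted) | CC(=O)O[C@@H]1[C@@H]2O[C@]2(C)CC[C@H]2[C@@H](I)CC[C@]12C
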